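**Strategy.** Numbering follows 3,4-dihydronaphthalene-2-carbaldehyde (ring A aromatic, ring B the carbocycle). Ring B is cut at the C1=C2 enal alkene and at the C4–C4a bond between the aryl-bearing methine and the arene carbon ortho to the C5 methoxy group. One TMSOTf-mediated cascade joins a C3-stereodefined gamma-lactol (a masked 4-aryl-4-hydroxy-3-(hydroxymethyl)butanal from an Evans aldol) with a 2-trimethylsilyl vanillin ether. A Mukaiyama-type condensation forms C1=C2, and the benzylic cation released at C4 closes C4–C4a by silicon-directed ipso Friedel–Crafts attack, trans to C3. The step exploits the para-oxygenated aryl group on C4, which makes C4 a latent benzylic cation two atoms from the enolisable C2.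

Key step: step 7

Assumption: lactol 11 equilibrates with its open hydroxy aldehyde and the isomeric five-membered lactol; all forms should converge in step 7, so it is drawn as one lactol with the anomeric centre unassigned.

Step 1
Reactants: 1 vanillin
Product: 2 3-methoxy-4-(triisopropylsilyloxy)benzaldehyde
Conditions: TIPSCl, imidazole, DMF, rt
Reagents that add atoms: triisopropylsilyl chloride CC(C)[Si](Cl)(C(C)C)C(C)C
Why: Phenol silylation under imidazole catalysis is routine, and the bulky aryl TIPS ether should survive the organolithium, hydride and Lewis-acid steps that follow.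

Step 2
Reactants: 2 3-methoxy-4-(triisopropylsilyloxy)benzaldehyde
Product: 4 3-methoxy-4-(triisopropylsilyloxy)-2-(trimethylsilyl)benzaldehyde, via ortho-lithiated alpha-amino alkoxide 3 (not isolated)
Conditions: Me2NCH2CH2N(Me)Li (from Me2NCH2CH2NHMe and n-BuLi), THF, −20 °C; n-BuLi (3 equiv), −20 °C; TMSCl, −78 °C to rt; aq. NH4Cl
Reagents that add atoms: chlorotrimethylsilane C[Si](C)(C)Cl
Why: Directed ortho-metalation, in which the in situ alpha-amino alkoxide (masked aldehyde) and the methoxy group together direct n-BuLi to the carbon between them, and the aryllithium is silylated before work-up releases the aldehyde.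

Step 3
Reactants: 5 (S)-4-benzyl-1,3-oxazolidin-2-one; 6 pent-4-enoyl chloride
Product: 7 (4S)-4-benzyl-3-(pent-4-enoyl)-1,3-oxazolidin-2-one
Conditions: n-BuLi, THF, −78 °C; then 6, −78 to 0 °C
Reagents that add atoms: none
Why: N-acylation of the lithiated oxazolidinone with an acid chloride is the standard route to the imide.

Step 4
Reactants: 7 (4S)-4-benzyl-3-(pent-4-enoyl)-1,3-oxazolidin-2-one; 2 3-methoxy-4-(triisopropylsilyloxy)benzaldehyde
Product: 9 (4S)-4-benzyl-3-[(2S)-2-[(S)-hydroxy[3-methoxy-4-(triisopropylsilyloxy)phenyl]methyl]pent-4-enoyl]-1,3-oxazolidin-2-one, via Z boron enolate 8 (not isolated)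
Conditions: Bu2BOTf, iPr2NEt, CH2Cl2, −78 to 0 °C; then 2, −78 to 0 °C; pH 7 buffer, MeOH, H2O2
Reagents that add atoms: none
Why: Evans syn aldol, in which the Z boron enolate reacts through a closed chair transition state on the face away from the benzyl group; this sets the (2S) alpha centre that becomes C3 of the target, while the carbinol centre is lost later.

Step 5
Reactants: 9 aldol adduct
Product: 10 (1S,2R)-1-[3-methoxy-4-(triisopropylsilyloxy)phenyl]-2-(prop-2-en-1-yl)propane-1,3-diol
Conditions: LiBH4, H2O (1 equiv), Et2O, 0 °C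
Reagents that add atoms: none
Why: Hydride reduction with LiBH4 is selective for the exocyclic imide carbonyl, so it should remove the auxiliary and give the 1,3-diol without touching the alkene or the aryl silyl ether.

Step 6
Reactants: 10 (1S,2R)-1-[3-methoxy-4-(triisopropylsilyloxy)phenyl]-2-(prop-2-en-1-yl)propane-1,3-diol
Product: 11 (4R,5S)-4-(hydroxymethyl)-5-[3-methoxy-4-(triisopropylsilyloxy)phenyl]oxolan-2-ol
Conditions: K2OsO4·2H2O (cat.), NaIO4, 2,6-lutidine, dioxane/H2O, rt
Reagents that add atoms: sodium periodate [Na+].[O-]I(=O)(=O)=O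
Why: Lemieux–Johnson oxidation should cleave the terminal alkene to the aldehyde, which closes at once to the five-membered lactol, and it avoids ozone in the presence of the electron-rich arene.

Step 7
Reactants: 11 (4R,5S)-4-(hydroxymethyl)-5-[3-methoxy-4-(triisopropylsilyloxy)phenyl]oxolan-2-ol; 4 3-methoxy-4-(triisopropylsilyloxy)-2-(trimethylsilyl)benzaldehyde
Product: 14 (3R,4S)-3-(hydroxymethyl)-5-methoxy-4-[3-methoxy-4-(triisopropylsilyloxy)phenyl]-6-(triisopropylsilyloxy)-3,4-dihydronaphthalene-2-carbaldehyde, via silylated 2,3-dihydrofuran 12 (not isolated), via silyloxy tetralin aldehyde 13 (not isolated)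
Conditions: TMSOTf (4 equiv), iPr2NEt (3.3 equiv), CH2Cl2, −78 °C to rt; then 1 M HCl, THF, 0 °C
Reagents that add atoms: none
Why: Proposed new method: TMSOTf/iPr2NEt should silylate 11 and eliminate its anomeric silyloxy group to the cyclic enol ether 12, whose beta carbon adds in Mukaiyama fashion to the silyl-activated aldehyde of 4 (C1–C2 bond); the 2-aryl oxocarbenium ion so formed opens at its benzylic C–O bond to a 4-silyloxybenzyl cation at C4, which is attacked by the tethered arene at the silicon-bearing carbon (C4–C4a bond, loss of Me3Si+ that regenerates TMSOTf) to give 13, and elimination of silanol then gives the C1=C2 enal. The closest known reaction types are the one-pot enol ether formation/Mukaiyama aldol with TMSOTf and an amine base, the acid-induced rearrangement of 2,5-diaryltetrahydrofuran lignans to 1-aryl-1,2-dihydronaphthalenes, and silicon-directed ipso Friedel–Crafts (Pictet–Spengler-type) ring closure. Ring B is the only ring closed, by intramolecular electrophilic ipso substitution in which the arene attacks the exocyclic C4 cation (six-membered, endo to the arene pi bond). C4 is the only new stereocentre: the planar cation should cyclise through a half-chair with the aryl group anti to the C3 CH2OSiMe3 group, giving the 3,4-trans (3R,4S) product, with C3 carried unchanged from 11. The step needs closure ortho rather than para to the methoxy group, secured by beta-silyl-stabilised ipso attack at C4a, and ionisation at C4 rather than C1, secured because the oxocarbenium oxygen makes the C4–O bond the leaving group only after C1–C2 has formed; the amine buffer guards 4 against protodesilylation.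

Step 8
Reactants: 14 bis-TIPS ether of the target
Product: 15 vitedoin A, (3R,4S)-6-hydroxy-4-(4-hydroxy-3-methoxyphenyl)-3-(hydroxymethyl)-5-methoxy-3,4-dihydronaphthalene-2-carbaldehyde
Conditions: TBAF, AcOH, THF, 0 °C
Reagents that add atoms: none
Why: Fluoride desilylation should cleave both aryl silyl ethers, and the acetic acid buffer keeps the phenols protonated so the gamma-hydroxy enal and both stereocentres stay untouched.

**Compound list**

1 | vanillin | COc1cc(C=O)ccc1O | starting material
2 | 3-methoxy-4-(triisopropylsilyloxy)benzaldehyde | COc1cc(C=O)ccc1O[Si](C(C)C)(C(C)C)C(C)C | intermediate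
3 | lithium [2-lithio-3-methoxy-4-(triisopropylsilyloxy)phenyl]{[2-(dimethylamino)ethyl](methyl)amino}methanolate (not isolated) | COc1c([Li])c(C(O[Li])N(C)CCN(C)C)ccc1O[Si](C(C)C)(C(C)C)C(C)C | intermediate
4 | 3-methoxy-4-(triisopropylsilyloxy)-2-(trimethylsilyl)benzaldehyde | COc1c([Si](C)(C)C)c(C=O)ccc1O[Si](C(C)C)(C(C)C)C(C)C | intermediate
5 | (S)-4-benzyl-1,3-oxazolidin-2-one | O=C1OC[C@H](Cc2ccccc2)N1 | starting material
6 | pent-4-enoyl chloride | C=CCCC(Cl)=O | starting material
7 | (4S)-4-benzyl-3-(pent-4-enoyl)-1,3-oxazolidin-2-one | C=CCCC(=O)N1[C@@H](Cc2ccccc2)COC1=O | intermediate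
8 | (Z)-dibutylboron enolate of 7 (not isolated) | C=CC/C=C(\OB(CCCC)CCCC)N1[C@@H](Cc2ccccc2)COC1=O | intermediate
9 | (4S)-4-benzyl-3-[(2S)-2-[(S)-hydroxy[3-methoxy-4-(triisopropylsilyloxy)phenyl]methyl]pent-4-enoyl]-1,3-oxazolidin-2-one | C=CC[C@H](C(=O)N1[C@@H](Cc2ccccc2)COC1=O)[C@H](O)c1ccc(O[Si](C(C)C)(C(C)C)C(C)C)c(OC)c1 | intermediate
10 | (1S,2R)-1-[3-methoxy-4-(triisopropylsilyloxy)phenyl]-2-(prop-2-en-1-yl)propane-1,3-diol | C=CC[C@H](CO)[C@H](O)c1ccc(O[Si](C(C)C)(C(C)C)C(C)C)c(OC)c1 | intermediate
11 | (4R,5S)-4-(hydroxymethyl)-5-[3-methoxy-4-(triisopropylsilyloxy)phenyl]oxolan-2-ol (anomer mixture) | OC1C[C@H](CO)[C@H](O1)c1ccc(O[Si](C(C)C)(C(C)C)C(C)C)c(OC)c1 | intermediate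
12 | (2S,3R)-2-[3-methoxy-4-(triisopropylsilyloxy)phenyl]-3-[(trimethylsilyloxy)methyl]-2,3-dihydrofuran (not isolated) | C1=C[C@H](CO[Si](C)(C)C)[C@@H](c2ccc(O[Si](C(C)C)(C(C)C)C(C)C)c(OC)c2)O1 | intermediate
13 | (3R,4S)-5-methoxy-4-[3-methoxy-4-(triisopropylsilyloxy)phenyl]-6-(triisopropylsilyloxy)-1-(trimethylsilyloxy)-3-[(trimethylsilyloxy)methyl]-1,2,3,4-tetrahydronaphthalene-2-carbaldehyde (C1 and C2 unassigned, not isolated) | COc1cc([C@H]2c3c(ccc(O[Si](C(C)C)(C(C)C)C(C)C)c3OC)C(O[Si](C)(C)C)C(C=O)[C@@H]2CO[Si](C)(C)C)ccc1O[Si](C(C)C)(C(C)C)C(C)C | intermediate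
14 | (3R,4S)-3-(hydroxymethyl)-5-methoxy-4-[3-methoxy-4-(triisopropylsilyloxy)phenyl]-6-(triisopropylsilyloxy)-3,4-dihydronaphthalene-2-carbaldehyde | COc1cc([C@H]2c3c(ccc(O[Si](C(C)C)(C(C)C)C(C)C)c3OC)C=C(C=O)[C@@H]2CO)ccc1O[Si](C(C)C)(C(C)C)C(C)C | intermediate
15 | vitedoin A, (3R,4S)-6-hydroxy-4-(4-hydroxy-3-methoxyphenyl)-3-(hydroxymethyl)-5-methoxy-3,4-dihydronaphthalene-2-carbaldehyde | COc1cc([C@H]2c3c(ccc(O)c3OC)C=C(C=O)[C@@H]2CO)ccc1O | target

**Step count.** Total: 8 steps. Longest linear sequence: 6 steps (steps 3, 4, 5, 6, 7, 8, or equally steps 1, 4, 5, 6, 7, 8).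

**Steps most likely to fail**

Step 7 (Proposed new method). The benzylic C–O bond may ionise before the C1–C2 bond has formed, with loss of the C3 proton to a styrene and erosion of the C3 centre. The silyloxy-bearing C1 may ionise instead, so that the other aryl ring closes. The ring may also close para to the methoxy group after protodesilylation. The fallback is stepwise and uses known reaction types. From 11 and 4, amine-catalysed cross-aldol condensation (pyrrolidine, benzoic acid, CH2Cl2, rt) would give (2E)-2-{(1S,2R)-1,3-dihydroxy-1-[3-methoxy-4-(triisopropylsilyloxy)phenyl]propan-2-yl}-3-[3-methoxy-4-(triisopropylsilyloxy)-2-(trimethylsilyl)phenyl]prop-2-enal F1, in which C1 no longer carries oxygen. Treating F1 with TFA in CH2Cl2 at −20 °C would then ionise the benzylic alcohol with the arene already tethered and close ring B by ipso Friedel–Crafts alkylation, returning to 14.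

Step 2. Metalation may occur at another ring position, or the long lithiation may lead to butyl addition to the masked aldehyde or cleavage of the silyl ether. The fallback sets out from 2. Trimethyl orthoformate and TsOH in MeOH would give [4-(dimethoxymethyl)-2-methoxyphenoxy]triisopropylsilane F2. Lithiation with n-BuLi in Et2O at 0 °C, directed by the acetal and the methoxy group, followed by TMSCl would give [4-(dimethoxymethyl)-2-methoxy-3-(trimethylsilyl)phenoxy]triisopropylsilane F3. Mild hydrolysis (oxalic acid, wet silica, CH2Cl2) would give 4.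

Step 8. The phenoxide-conjugated enal may degrade under base, or silyl groups may migrate to the primary alcohol during fluoride treatment. The fallback sets out from 14. Luche reduction (NaBH4, CeCl3·7H2O, MeOH, 0 °C) would give [(1S,2R)-8-methoxy-1-[3-methoxy-4-(triisopropylsilyloxy)phenyl]-7-(triisopropylsilyloxy)-1,2-dihydronaphthalene-2,3-diyl]dimethanol F4. TBAF in THF would then give 4-[(1S,2R)-7-hydroxy-2,3-bis(hydroxymethyl)-8-methoxy-1,2-dihydronaphthalen-1-yl]-2-methoxyphenol F5 with no enal present. MnO2 in CH2Cl2 would oxidise only the allylic alcohol and reach 15.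

Further compounds
F1 | step 7 | (2E)-2-{(1S,2R)-1,3-dihydroxy-1-[3-methoxy-4-(triisopropylsilyloxy)phenyl]propan-2-yl}-3-[3-methoxy-4-(triisopropylsilyloxy)-2-(trimethylsilyl)phenyl]prop-2-enal | COc1cc([C@@H](O)[C@@H](CO)/C(C=O)=C\c2ccc(O[Si](C(C)C)(C(C)C)C(C)C)c(OC)c2[Si](C)(C)C)ccc1O[Si](C(C)C)(C(C)C)C(C)C
F2 | step 2 | [4-(dimethoxymethyl)-2-methoxyphenoxy]triisopropylsilane | COc1cc(C(OC)OC)ccc1O[Si](C(C)C)(C(C)C)C(C)C
F3 | step 2 | [4-(dimethoxymethyl)-2-methoxy-3-(trimethylsilyl)phenoxy]triisopropylsilane | COc1c([Si](C)(C)C)c(C(OC)OC)ccc1O[Si](C(C)C)(C(C)C)C(C)C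
F4 | step 8 | [(1S,2R)-8-methoxy-1-[3-methoxy-4-(triisopropylsilyloxy)phenyl]-7-(triisopropylsilyloxy)-1,2-dihydronaphthalene-2,3-diyl]dimethanol | COc1cc([C@H]2c3c(ccc(O[Si](C(C)C)(C(C)C)C(C)C)c3OC)C=C(CO)[C@@H]2CO)ccc1O[Si](C(C)C)(C(C)C)C(C)C
F5 | step 8 | 4-[(1S,2R)-7-hydroxy-2,3-bis(hydroxymethyl)-8-methoxy-1,2-dihydronaphthalen-1-yl]-2-methoxyphenol | COc1cc([C@H]2c3c(ccc(O)c3OC)C=C(CO)[C@@H]2CO)ccc1O
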